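The numbers in the tables are simulated for an exercise, and the scatter is random.

Time first: you wanted the flasks at 50 min, twice the last alpha reading, so I reckoned a decay rather than a climb.

| flask | starting material | reagent | temperature | remark | time |
|---|---|---|---|---|---|
| alpha | 0.037 M | 0.50 equiv | 40 °C | run made earlier |  |
| theta | 0.40 M | 0.50 equiv | 51 °C | run made earlier |  |
| zeta | 0.10 M | 0.73 equiv | 40 °C | run made earlier |  |
| ash | 0.10 M | 0.500 equiv | 35 °C |  | 50 min |
| birch | 0.30 M | 0.500 equiv | 50 °C |  | 50 min |
| maple | 0.025 M | 0.500 equiv | 35 °C |  | 50 min |
| oak | 0.10 M | 0.750 equiv | 55 °C |  | 50 min |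

| alpha: time / min | alpha: target / % | theta: time / min | theta: target / % | zeta: time / min | zeta: target / % |
|---|---|---|---|---|---|
| 2.00 | 10 | 2.50 | 31 | 3.00 | 26 |
| 5.00 | 17 | 5.00 | 34 | 8.00 | 29 |
| 10.0 | 18 | 10.0 | 28 | 15.0 | 25 |
| 25.0 | 12 | 12.0 | 32 | 25.0 | 17 |

(readings scatter by 2 percentage points)

1. all flasks from highest to lowest amount of target, in percent of the starting material charged, at 50 min (ash / birch / maple / oak)
2. the same order at 3.0 h (ash / birch / maple / oak)
3. the amount of target, in percent of the starting material charged of the flask you put first, at 50 min
4. the amount of target, in percent of the starting material charged of the flask you put last, at 50 min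

- steps thought possible: starting material + reagent <-> target; 2 reagent -> self-condensation product

Alpha gave its top reading of 18% at 10.0 min and then fell slowly, so I took the addition as balanced from there on (a pre-equilibrium) and asked what it left free, since self-condensation consumes free reagent, not target. Counting reagent not in target as free, alpha gave 0.562 for the hold, target over free reagent, each as a fraction of the starting material charged. That is a reading, with its scatter. I scaled it with the charge at alpha's 40 °C, which gave birch 4.56, ash and oak 1.52, and maple 0.380. I left temperature out of this scaling as an assumption of mine: theta, at 51 °C, also differed from alpha in charge, 0.40 M against 0.037 M, so that pair did not separate heat from charge.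

Alpha's fall to 12% at 25.0 min gave a second-order constant for reagent loss of 4.40 L mol⁻¹ min⁻¹. The free share of the reagent enters that loss squared, and it was 0.180 in birch against 0.725 in maple. So at 50 min I had birch 19.8%, oak 12.6%, ash 11.0% and maple 5.64%. I kept that order at 3.0 h, with oak at 4.37% and ash at 4.17% barely apart.

Your hunch, the forecast, differed from mine: ash > birch > maple > oak at 50 min and ash > birch > maple > oak at 3.0 h, with ash at 17% (13% to 22%) and oak at 6% (3% to 10%), on the ground that “Higher concentration helps by storing reagent as target, and heat hurts”.

The flasks gave birch > oak > ash > maple at 50 min and birch > oak > ash > maple at 3.0 h.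

    starting material + reagent ⇌ target (K = 21.0 L mol⁻¹, k = 0.0521 L mol⁻¹ s⁻¹, Ea = 55.0 kJ mol⁻¹, ΔH = 34.0 kJ mol⁻¹)
    2 reagent → self-condensation product (k = 0.0408 L mol⁻¹ s⁻¹, Ea = 49.0 kJ mol⁻¹)
    (constants at 35 °C)

Birch stood at 20.1% and maple at 7.04%, with oak at 15.3% and ash at 12.1%. The hold read from birch at 50 min was 9.62, twice my 4.56. The neighbour was maple stopped at 12 min, with its charges and temperature unchanged. The same hold of 0.380 and the same constant gave 10.2% target there. That flask held 11.2% target, with 47% of its reagent free.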